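**Retrosynthetic overview**

1. Target 26 ← 8α-hydroxy dibenzyl ester 24 (acetylation, hydrogenolysis) ← dihydroxy diacid 21 ← 7α,8α-epoxide 19. The C8 oxygen comes from α-face epoxidation of a C7=C8 alkene and hydride opening at C7.
2. At C4 a gem-diester is differentiated: the equatorial ester is hydrolysed first (C18 acid) and the remaining axial ester is reduced and deoxygenated (C19 methyl).
3. 19 ← Δ7 triester 18 ← Δ6 aldehyde 14, by two-carbon Wittig extension at C11, conjugate reduction and a C6=C7 → C7=C8 shift.
4. Feature used: C5, C10, C9 and C8 are contiguous in ring B and C9 carries C11. Ring B is therefore the cyclohexene of a [4+2] between a C9=C10 β-methyl enal and a C5=C6–C7=C8 diene tethered through C1–C4; rings A and B close together in step 9 and no other ring is formed.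
5. Trienal 13 ← deconjugative α-alkylation of pentenylidene malonate 3 (from 1 + 2) with iodide 9, whose E-trisubstituted alkene is taken from geranyl acetate 4.

Key step: step 9

Remark on numbering: labdane numbering is used for the bicyclic compounds (ring A = C1–C5, C10; ring B = C5–C10; C18 = 4α, equatorial; C19 = 4β, axial; C17 on C8; C20 on C10; side chain C11–C13 on C9). All have 5α-H, 10β-methyl and the 9β side chain (9α-H).

The route is written for the enantiomer of the α,α-diphenylprolinol-derived oxazaborolidinium ion that covers the C9-re face of the bound s-trans enal, so that bonding occurs at the C9-si face.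

**Route**

Step 1
Reactants: 1 dimethyl malonate; 2 (E)-pent-2-enal
Product: 3 dimethyl 2-[(E)-pent-2-enylidene]malonate
Conditions: TiCl4, pyridine, THF, 0 °C → rt
Reagents that add atoms: none
Why: TiCl4/pyridine-mediated Knoevenagel condensation, in which the titanium malonate enolate adds 1,2 to the aldehyde and the aldolate eliminates, which avoids the 1,4-addition that amine catalysts favour with enals and leaves the E alkene of 2 in place.

Step 2
Reactants: 4 geranyl acetate
Product: 5 6,7-epoxygeranyl acetate (racemic at the epoxide CH)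
Conditions: mCPBA (1.0 equiv), NaHCO3, CH2Cl2, 0 °C
Reagents that add atoms: mCPBA, O=C(OO)c1cccc(Cl)c1
Why: Prilezhaev epoxidation, chemoselective for the electron-rich C6=C7 alkene because the C2=C3 alkene is deactivated by the allylic acetate; the new stereocentre is removed in step 3, so the racemic epoxide serves.

Step 3
Reactants: 5 6,7-epoxygeranyl acetate
Product: 7 (E)-3-methyl-6-oxohex-2-enyl acetate, via vicinal diol 6 (not isolated)
Conditions: H5IO6, THF–H2O, 0 °C
Reagents that add atoms: none
Why: One-pot acid-promoted epoxide hydrolysis (water attacks the tertiary carbon) and Malaprade glycol cleavage, which removes the isopropylidene end as acetone, keeps the epoxide oxygen as the aldehyde oxygen and does not touch the E-trisubstituted alkene that becomes C9=C10.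

Step 4
Reactants: 7 (E)-3-methyl-6-oxohex-2-enyl acetate
Product: 8 (E)-6-hydroxy-3-methylhex-2-enyl acetate
Conditions: NaBH4, MeOH, 0 °C
Reagents that add atoms: none
Why: Chemoselective borohydride reduction of the aldehyde at 0 °C, under which the allylic acetate and the alkene are stable.

Step 5
Reactants: 8 (E)-6-hydroxy-3-methylhex-2-enyl acetate
Product: 9 (E)-6-iodo-3-methylhex-2-enyl acetate
Conditions: I2, PPh3, imidazole, CH2Cl2, 0 °C → rt
Reagents that add atoms: iodine, II
Why: Appel-type iodination of the primary alcohol by SN2 displacement of the oxyphosphonium ion, neutral enough for the allylic acetate.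

Step 6
Reactants: 3 dimethyl 2-[(E)-pent-2-enylidene]malonate; 9 (E)-6-iodo-3-methylhex-2-enyl acetate
Product: 11 dimethyl 2-[(E)-6-acetoxy-4-methylhex-4-enyl]-2-[(1E,3E)-penta-1,3-dienyl]malonate, via sodium dienolate 10 (not isolated)
Conditions: NaH, THF–DMF, 0 °C; then 9, rt
Reagents that add atoms: none
Why: Deconjugative α-alkylation of an alkylidene malonate, in which NaH removes the ε-proton of 3 to give the extended enolate 10 and this reacts with the primary iodide at the malonate carbon, so that the alkenes move out of conjugation as the (1E,3E)-diene (1E from the s-trans geometry of 3, 3E from the thermodynamically preferred W-shaped anion).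

Step 7
Reactants: 11 dimethyl 2-[(E)-6-acetoxy-4-methylhex-4-enyl]-2-[(1E,3E)-penta-1,3-dienyl]malonate
Product: 12 dimethyl 2-[(E)-6-hydroxy-4-methylhex-4-enyl]-2-[(1E,3E)-penta-1,3-dienyl]malonate
Conditions: K2CO3 (cat.), MeOH, rt
Reagents that add atoms: none
Why: Base-catalysed transesterification (methanolysis) of the acetate; exchange at the malonate methyl esters is degenerate in methanol and the quaternary malonate carbon has no α-hydrogen through which the diene could move back into conjugation.

Step 8
Reactants: 12 dimethyl 2-[(E)-6-hydroxy-4-methylhex-4-enyl]-2-[(1E,3E)-penta-1,3-dienyl]malonate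
Product: 13 dimethyl 2-[(E)-4-methyl-6-oxohex-4-enyl]-2-[(1E,3E)-penta-1,3-dienyl]malonate
Conditions: MnO2, CH2Cl2, rt
Reagents that add atoms: none
Why: Chemoselective MnO2 oxidation of the allylic alcohol to the enal under neutral heterogeneous conditions, which keeps the E geometry that later decides the cis relation of the C10 methyl and C11.

Step 9
Reactants: 13 dimethyl 2-[(E)-4-methyl-6-oxohex-4-enyl]-2-[(1E,3E)-penta-1,3-dienyl]malonate
Product: 14 dimethyl 11-oxo-12,13,14,15,16-pentanorlabd-6-ene-18,19-dioate (trans-fused octalin; 9β-formyl, 8β-methyl, 10β-methyl, 5α-H)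
Conditions: enantiopure o-tolyl oxazaborolidine from α,α-diphenylprolinol (20 mol %, of the sense that gives 14), Tf2NH (18 mol %), CH2Cl2, −40 → 0 °C
Reagents that add atoms: none
Why: The protonated oxazaborolidine binds the formyl oxygen of 13 and the (1E,3E)-diene adds across C9=C10 in a concerted, asynchronous [4+2] cycloaddition, the closest known reaction being the chiral oxazaborolidinium-catalysed intramolecular Diels–Alder reaction of (2E,8E,10E)-trienals to trans-fused octalins. Ring B closes as the cyclohexene of the cycloaddition (bonds C5–C10 and C8–C9), and ring A closes in the same event through the four-carbon tether C1–C4, which folds as a chair (fused mode, tether on the diene terminus) and is helped by the gem-diester. At C9 and C10 suprafacial addition to the E-enal keeps the C10 methyl cis to the formyl group; at C5 the formyl-endo transition state has the tether exo on C10 and outside on the E diene terminus, which gives the trans ring fusion; at C8 the E,E-diene puts its methyl cis to the formyl group (this centre is erased in step 12). The absolute configuration comes from the catalyst, which covers the C9-re face of the s-trans enal so that C8 bonds to the C9-si face. The step needs endo over exo and enantioface selectivity: Lewis-acid binding strengthens the endo preference, the chair tether disfavours the cis-fused alternative, and the substrate carries no stereocentre that could interfere. The β,β-disubstituted enal is a more hindered dienophile than the usual members of this class, so reactivity is the main uncertainty and the temperature is raised only as far as needed.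

Step 10
Reactants: 14 dimethyl 11-oxo-12,13,14,15,16-pentanorlabd-6-ene-18,19-dioate; 15 methyl (triphenylphosphoranylidene)acetate
Product: 16 trimethyl (11E)-14,15,16-trinorlabda-6,11-diene-13,18,19-trioate
Conditions: toluene, 90 °C
Reagents that add atoms: none
Why: Wittig olefination with a stabilised ylide, E-selective and free of added base, so the C9 stereocentre α to the aldehyde (already the equatorial, more stable epimer) is not put at risk.

Step 11
Reactants: 16 trimethyl (11E)-14,15,16-trinorlabda-6,11-diene-13,18,19-trioate
Product: 17 trimethyl 14,15,16-trinorlabd-6-ene-13,18,19-trioate (8β-methyl, 8α-H)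
Conditions: Mg turnings, MeOH, 0 °C → rt
Reagents that add atoms: none
Why: Mg/MeOH conjugate reduction (single-electron transfer to the enoate and protonation by methanol), selective for the α,β-unsaturated ester over the isolated C6=C7 alkene and the hindered malonate esters.

Step 12
Reactants: 17 trimethyl 14,15,16-trinorlabd-6-ene-13,18,19-trioate
Product: 18 trimethyl 14,15,16-trinorlabd-7-ene-13,18,19-trioate
Conditions: RhCl3·3H2O (10 mol %), MeOH, 70 °C, sealed tube; stopped when 17 is consumed
Reagents that add atoms: none
Why: Rh–H-catalysed positional isomerisation of the alkene (hydrometalation from the open α face with Rh on the less hindered C7, then β-hydride elimination of the syn 8α-H) to the trisubstituted C7=C8 isomer, driven also by relief of the syn-axial C8-methyl/C10-methyl strain, while a further shift to C8=C9 would need Rh on the tertiary C8 and the crowded C5 side is disfavoured.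

Step 13
Reactants: 18 trimethyl 14,15,16-trinorlabd-7-ene-13,18,19-trioate
Product: 19 trimethyl 7α,8α-epoxy-14,15,16-trinorlabdane-13,18,19-trioate
Conditions: mCPBA, NaHCO3, CH2Cl2, 0 °C
Reagents that add atoms: mCPBA, O=C(OO)c1cccc(Cl)c1
Why: Prilezhaev epoxidation from the α face, because the β face of C7=C8 is screened by the axial C10 methyl and the C9 side chain, which sets the C8–O bond α (methyl β), and this bond is not broken again.

Step 14
Reactants: 19 trimethyl 7α,8α-epoxy-14,15,16-trinorlabdane-13,18,19-trioate
Product: 20 dipotassium 7α,8α-epoxy-19-methoxy-19-oxo-14,15,16-trinorlabdane-13,18-dioate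
Conditions: KOH (4 equiv), MeOH–H2O (4:1), 65 °C; evaporation and azeotropic drying (toluene), no acidification
Reagents that add atoms: potassium hydroxide, [K+].[OH-]
Why: Saponification (BAc2) of the unhindered C13 ester and of the equatorial C18 ester, while the axial C19 ester, syn-axial to the C10 methyl and now next to a carboxylate, resists, which makes C4 stereogenic with the carboxylate α; the product is kept as the salt because the free epoxy acid would open the epoxide at C8.

Step 15
Reactants: 20 dipotassium 7α,8α-epoxy-19-methoxy-19-oxo-14,15,16-trinorlabdane-13,18-dioate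
Product: 21 8α,19-dihydroxy-14,15,16-trinorlabdane-13,18-dioic acid
Conditions: LiEt3BH (6 equiv), THF, 0 → 65 °C; H2O; 1 M HCl to pH 4, 0 °C
Reagents that add atoms: none
Why: Lithium triethylborohydride reduces the remaining axial ester to the primary alcohol and opens the trisubstituted epoxide by SN2 attack at the secondary C7, which leaves the C8–O bond (8α-OH, 8β-methyl) intact, while the two carboxylates are not reduced.

Step 16
Reactants: 21 8α,19-dihydroxy-14,15,16-trinorlabdane-13,18-dioic acid
Product: 22 dibenzyl 8α,19-dihydroxy-14,15,16-trinorlabdane-13,18-dioate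
Conditions: BnBr (2.2 equiv), K2CO3, DMF, rt
Reagents that add atoms: benzyl bromide, BrCc1ccccc1
Why: O-Alkylation of the two carboxylates with benzyl bromide (SN2 at the benzylic carbon, so the hindrance at C4 matters little), the carbonate base being too weak to benzylate the primary and tertiary hydroxyl groups.

Step 17
Reactants: 22 dibenzyl 8α,19-dihydroxy-14,15,16-trinorlabdane-13,18-dioate
Product: 23 dibenzyl 8α-hydroxy-19-(imidazol-1-ylcarbonothioyloxy)-14,15,16-trinorlabdane-13,18-dioate
Conditions: 1,1'-thiocarbonyldiimidazole, DMAP (cat.), toluene, 80 °C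
Reagents that add atoms: 1,1'-thiocarbonyldiimidazole, S=C(n1ccnc1)n1ccnc1
Why: Thiocarbonylation of the primary (neopentyl) C19 hydroxyl, the tertiary 8α-hydroxyl being too hindered to react, as the first half of a Barton–McCombie deoxygenation.

Step 18
Reactants: 23 dibenzyl 8α-hydroxy-19-(imidazol-1-ylcarbonothioyloxy)-14,15,16-trinorlabdane-13,18-dioate
Product: 24 dibenzyl 8α-hydroxy-14,15,16-trinorlabdane-13,18-dioate
Conditions: Bu3SnH, AIBN, toluene, 110 °C
Reagents that add atoms: none
Why: Barton–McCombie radical deoxygenation, in which the stannyl radical adds to sulfur, the C19–O bond fragments to the primary radical at reflux and this abstracts hydrogen from Bu3SnH, which turns the axial substituent into the C19 methyl without touching a stereocentre or the benzyl esters.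

Step 19
Reactants: 24 dibenzyl 8α-hydroxy-14,15,16-trinorlabdane-13,18-dioate
Product: 25 dibenzyl 8α-acetoxy-14,15,16-trinorlabdane-13,18-dioate
Conditions: AcCl, N,N-dimethylaniline, CH2Cl2, 0 °C → rt
Reagents that add atoms: acetyl chloride, CC(=O)Cl
Why: Acylation of the hindered tertiary 8α-alcohol with acetyl chloride and N,N-dimethylaniline, conditions established for 8α-hydroxy labdanes, with retention at C8 because only the O–H bond reacts.

Step 20
Reactants: 25 dibenzyl 8α-acetoxy-14,15,16-trinorlabdane-13,18-dioate
Product: 26 8α-acetoxy-14,15,16-trinorlabdane-13,18-dioic acid (CNP0196050.1)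
Conditions: H2 (1 atm), 10% Pd/C, EtOAc, rt
Reagents that add atoms: none
Why: Hydrogenolysis of both benzyl esters over Pd/C under neutral conditions, which leaves the tertiary acetate and all stereocentres untouched and gives the diacid.

**Compound list**

1 | dimethyl malonate | COC(=O)CC(=O)OC | starting material
2 | (E)-pent-2-enal | CC/C=C/C=O | starting material
3 | dimethyl 2-[(E)-pent-2-enylidene]malonate | CC/C=C/C=C(C(=O)OC)C(=O)OC | intermediate
4 | geranyl acetate | CC(C)=CCC/C(C)=C/COC(C)=O | starting material
5 | 6,7-epoxygeranyl acetate (racemic epoxide) | CC1(C)OC1CC/C(C)=C/COC(C)=O | intermediate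
6 | (E)-6,7-dihydroxy-3,7-dimethyloct-2-enyl acetate (vicinal diol, not isolated) | CC(C)(O)C(O)CC/C(C)=C/COC(C)=O | intermediate
7 | (E)-3-methyl-6-oxohex-2-enyl acetate | O=CCC/C(C)=C/COC(C)=O | intermediate
8 | (E)-6-hydroxy-3-methylhex-2-enyl acetate | OCCC/C(C)=C/COC(C)=O | intermediate
9 | (E)-6-iodo-3-methylhex-2-enyl acetate | ICCC/C(C)=C/COC(C)=O | intermediate
10 | sodium dienolate of 3 (not isolated) | [Na+].COC(=O)[C-](/C=C/C=C/C)C(=O)OC | intermediate
11 | dimethyl 2-[(E)-6-acetoxy-4-methylhex-4-enyl]-2-[(1E,3E)-penta-1,3-dienyl]malonate | COC(=O)C(C(=O)OC)(/C=C/C=C/C)CCC/C(C)=C/COC(C)=O | intermediate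
12 | dimethyl 2-[(E)-6-hydroxy-4-methylhex-4-enyl]-2-[(1E,3E)-penta-1,3-dienyl]malonate | COC(=O)C(C(=O)OC)(/C=C/C=C/C)CCC/C(C)=C/CO | intermediate
13 | dimethyl 2-[(E)-4-methyl-6-oxohex-4-enyl]-2-[(1E,3E)-penta-1,3-dienyl]malonate | COC(=O)C(C(=O)OC)(/C=C/C=C/C)CCC/C(C)=C/C=O | intermediate
14 | dimethyl 11-oxo-12,13,14,15,16-pentanorlabd-6-ene-18,19-dioate (9β-CHO, 8β-Me, 10β-Me, 5α-H) | C[C@H]1C=C[C@@H]2[C@](C)(CCCC2(C(=O)OC)C(=O)OC)[C@H]1C=O | intermediate
15 | methyl (triphenylphosphoranylidene)acetate | COC(=O)C=P(c1ccccc1)(c1ccccc1)c1ccccc1 | starting material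
16 | trimethyl (11E)-14,15,16-trinorlabda-6,11-diene-13,18,19-trioate | C[C@H]1C=C[C@@H]2[C@](C)(CCCC2(C(=O)OC)C(=O)OC)[C@H]1/C=C/C(=O)OC | intermediate
17 | trimethyl 14,15,16-trinorlabd-6-ene-13,18,19-trioate | C[C@H]1C=C[C@@H]2[C@](C)(CCCC2(C(=O)OC)C(=O)OC)[C@H]1CCC(=O)OC | intermediate
18 | trimethyl 14,15,16-trinorlabd-7-ene-13,18,19-trioate | CC1=CC[C@@H]2[C@](C)(CCCC2(C(=O)OC)C(=O)OC)[C@H]1CCC(=O)OC | intermediate
19 | trimethyl 7α,8α-epoxy-14,15,16-trinorlabdane-13,18,19-trioate | C[C@@]12O[C@@H]1C[C@@H]1[C@](C)(CCCC1(C(=O)OC)C(=O)OC)[C@H]2CCC(=O)OC | intermediate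
20 | dipotassium 7α,8α-epoxy-19-methoxy-19-oxo-14,15,16-trinorlabdane-13,18-dioate | C[C@@]12O[C@@H]1C[C@@H]1[C@](C)(CCC[C@]1(C(=O)[O-])C(=O)OC)[C@H]2CCC(=O)[O-].[K+].[K+] | intermediate
21 | 8α,19-dihydroxy-14,15,16-trinorlabdane-13,18-dioic acid | C[C@@]1(O)CC[C@@H]2[C@](C)(CCC[C@@]2(CO)C(=O)O)[C@H]1CCC(=O)O | intermediate
22 | dibenzyl 8α,19-dihydroxy-14,15,16-trinorlabdane-13,18-dioate | C[C@@]1(O)CC[C@@H]2[C@](C)(CCC[C@@]2(CO)C(=O)OCc2ccccc2)[C@H]1CCC(=O)OCc1ccccc1 | intermediate
23 | dibenzyl 8α-hydroxy-19-(imidazol-1-ylcarbonothioyloxy)-14,15,16-trinorlabdane-13,18-dioate | C[C@@]1(O)CC[C@@H]2[C@](C)(CCC[C@@]2(COC(=S)n2ccnc2)C(=O)OCc2ccccc2)[C@H]1CCC(=O)OCc1ccccc1 | intermediate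
24 | dibenzyl 8α-hydroxy-14,15,16-trinorlabdane-13,18-dioate | C[C@@]1(O)CC[C@@H]2[C@](C)(CCC[C@@]2(C)C(=O)OCc2ccccc2)[C@H]1CCC(=O)OCc1ccccc1 | intermediate
25 | dibenzyl 8α-acetoxy-14,15,16-trinorlabdane-13,18-dioate | CC(=O)O[C@]1(C)CC[C@@H]2[C@](C)(CCC[C@@]2(C)C(=O)OCc2ccccc2)[C@H]1CCC(=O)OCc1ccccc1 | intermediate
26 | 8α-acetoxy-14,15,16-trinorlabdane-13,18-dioic acid (CNP0196050.1) | CC(=O)O[C@]1(C)CC[C@@H]2[C@](C)(CCC[C@@]2(C)C(=O)O)[C@H]1CCC(=O)O | target

**Step count and risks**

Total: 20 steps. Longest linear sequence: 19 steps (geranyl acetate 4 → 26, steps 2–20).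

Step 9 (key cycloaddition). The β,β-disubstituted enal may be too unreactive toward the cationic boron catalyst at low temperature. Warming may then cost enantioface selectivity or decompose the diene, and the syn-axial C10-methyl/C19-ester contact that develops in the chair tether may let the exo (cis-fused) mode compete. The fallback replaces catalyst control by auxiliary control and runs from 13 back to 14. Pinnick oxidation of 13 (NaClO2, NaH2PO4, 2-methylbut-2-ene, t-BuOH–H2O) would give the (E)-trienoic acid F1. Pivaloyl chloride/Et3N would convert it into the mixed pivalic anhydride F2, which acylates lithiated (S)-4-benzyloxazolidin-2-one to the N-enoyl oxazolidinone F3. Me2AlCl (CH2Cl2, −30 → 0 °C) should then promote the intramolecular Diels–Alder reaction through the chelated s-cis imide, with the benzyl group covering the C9-re face, to give the trans-fused adduct imide F4. LiBH4/MeOH (THF, 0 °C) would cleave the auxiliary to the C11 primary alcohol F5, the hindered malonate esters reacting far more slowly, and Dess–Martin oxidation returns aldehyde 14.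

Step 12 (alkene shift). The migration may not stop at C7=C8: over-migration to the tetrasubstituted C8=C9 alkene would destroy the C9 stereocentre, and migration toward C5=C6 or incomplete conversion would give inseparable positional isomers. The fallback is a stepwise transposition through a C7 ketone and runs from 17 back to 18. Hydroboration–oxidation (BH3·THF, 0 °C; NaBO3) from the α face, with boron on the less hindered C7, would give the 7α-alcohol F6. Dess–Martin oxidation would give the 7-ketone F7. Tf2O with 2,6-di-tert-butyl-4-methylpyridine should give the more substituted C7=C8 enol triflate F8, and Pd(OAc)2/PPh3, Bu3N, HCO2H (DMF, 60 °C) would reduce the C–OTf bond to give 18.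

Step 15 (double reduction). Hydride attack at C7 runs against the trans-diaxial preference of the locked ring and takes place on a poorly soluble salt, so the epoxide may open slowly or isomerise to an allylic alcohol, and reduction of the axial ester may be incomplete. The fallback installs the C8 oxygen by radical Markovnikov hydration and decouples the ester reduction; it runs from 18 back to 21. Mukaiyama hydration of 18 (Mn(dpm)3, PhSiH3, O2, i-PrOH, 0 °C; then PPh3) should give the 8α-hydroxy triester F9. Oxygen trapping of the C8 radical anti to the syn-axial C10 methyl is expected to be favoured, and any 8-epimer would have to be separated. KOH in MeOH–H2O followed by acidification would give the 8α-hydroxy diacid monoester F10, which can be handled as the free acid because no epoxide is present. LiBH4 (THF, 50 °C) would then reduce the axial ester in the presence of the carboxylates to give 21.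

Further compounds
F1 | step 9 | (2E)-7,7-bis(methoxycarbonyl)-3-methyl-dodeca-2,8E,10E-trienoic acid (acid from 13) | COC(=O)C(C(=O)OC)(/C=C/C=C/C)CCC/C(C)=C/C(=O)O
F2 | step 9 | mixed pivalic anhydride of F1 | COC(=O)C(C(=O)OC)(/C=C/C=C/C)CCC/C(C)=C/C(=O)OC(=O)C(C)(C)C
F3 | step 9 | (S)-4-benzyl-3-[(E)-enoyl]oxazolidin-2-one of F1 | COC(=O)C(C(=O)OC)(/C=C/C=C/C)CCC/C(C)=C/C(=O)N1[C@@H](Cc2ccccc2)COC1=O
F4 | step 9 | trans-fused Diels–Alder adduct imide (9β-acyl, 8β-Me, 10β-Me, 5α-H) | C[C@H]1C=C[C@@H]2[C@](C)(CCCC2(C(=O)OC)C(=O)OC)[C@H]1C(=O)N1[C@@H](Cc2ccccc2)COC1=O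
F5 | step 9 | dimethyl 11-hydroxy-12,13,14,15,16-pentanorlabd-6-ene-18,19-dioate | C[C@H]1C=C[C@@H]2[C@](C)(CCCC2(C(=O)OC)C(=O)OC)[C@H]1CO
F6 | step 12 | trimethyl 7α-hydroxy-14,15,16-trinorlabdane-13,18,19-trioate (8β-Me) | C[C@H]1[C@H](O)C[C@@H]2[C@](C)(CCCC2(C(=O)OC)C(=O)OC)[C@H]1CCC(=O)OC
F7 | step 12 | trimethyl 7-oxo-14,15,16-trinorlabdane-13,18,19-trioate (8β-Me) | C[C@H]1C(=O)C[C@@H]2[C@](C)(CCCC2(C(=O)OC)C(=O)OC)[C@H]1CCC(=O)OC
F8 | step 12 | trimethyl 7-(trifluoromethylsulfonyloxy)-14,15,16-trinorlabd-7-ene-13,18,19-trioate | CC1=C(OS(=O)(=O)C(F)(F)F)C[C@@H]2[C@](C)(CCCC2(C(=O)OC)C(=O)OC)[C@H]1CCC(=O)OC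
F9 | step 15 | trimethyl 8α-hydroxy-14,15,16-trinorlabdane-13,18,19-trioate | C[C@@]1(O)CC[C@@H]2[C@](C)(CCCC2(C(=O)OC)C(=O)OC)[C@H]1CCC(=O)OC
F10 | step 15 | 8α-hydroxy-19-methoxy-19-oxo-14,15,16-trinorlabdane-13,18-dioic acid | C[C@@]1(O)CC[C@@H]2[C@](C)(CCC[C@]2(C(=O)O)C(=O)OC)[C@H]1CCC(=O)O
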